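**Strategy.** The flavanone is cut across ring C at O1–C2 and C3–C4. The C4a–C8a edge of the phloroglucinol ring A, with C4 attached, becomes an ethoxy-substituted ortho-quinone methide, and C2–C3 with ring B becomes a 2-hydroxystyrene. One chiral phosphoric acid-catalysed three-component [4+2] (aldehyde, triethyl orthoformate, styrene) forms both bonds, closes ring C and sets C2 as S; C4 arrives as an ether that is later converted into the ketone. The methide precursor is a 3,5-diprenyl phloroglucinol aldehyde with one free ortho hydroxyl and two silyl ethers. The styrene carries the 3-prenyl group, a free 2-hydroxyl for catalyst binding and a 4-silyl ether.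

Key step: step 7

**Remarks on the chemistry**
- Abbreviations: prenyl = 3-methylbut-2-en-1-yl; TBS = tert-butyldimethylsilyl; TIPS = triisopropylsilyl; (R)-TRIP = (R)-3,3'-bis(2,4,6-triisopropylphenyl)-1,1'-binaphthyl-2,2'-diyl hydrogen phosphate. Flavan numbering is used from step 7 on.
- Structure check: the target is (2S)-5,7-dihydroxy-2-(2,4-dihydroxy-3-prenylphenyl)-6,8-diprenylchroman-4-one. At C2 the priorities are O1 > C1' > C3 > H, and the SMILES descriptor corresponds to S. No error was found in constitution or descriptor.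
- Assumption: (R)-TRIP is written as the antipode that gives 2S, by analogy with 2-hydroxystyrene/ortho-quinone methide cycloadditions. If the first run shows the 2R series, (S)-TRIP is used and nothing else changes.
- Design of the aldehyde: it enters the key step as the 4,6-bis-TBS ether 4, not as the free triol 3. A free 5-hydroxyl in the adduct would sit ortho to the C4 ether and could form a second ortho-quinone methide. A free 7-hydroxyl would open a para-quinone methide channel. Free ring-A phenols would also make the later flavan-4-ol and its oxidation fragile.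
- Design of the 2'-hydroxyl: the styrene 2-hydroxyl stays free for catalyst binding. In the adduct this hydroxyl can reach C4 and would close a 2'-O–C4 bridged ether whenever C4 is ionised, so it is silylated (step 8) before the ethoxy group is exchanged.
- Ring-B aldehyde: it is built by O-alkylation and Claisen rearrangement, which needs no acid-labile acetal protecting group next to a prenyl group.

**Route**

Step 1
Reactants: 1 2,4,6-trihydroxybenzaldehyde; 2 prenyl bromide (1-bromo-3-methylbut-2-ene)
Product: 3 2,4,6-trihydroxy-3,5-diprenylbenzaldehyde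
Conditions: 2 (2.1 equiv), 10% aq KOH, 0 °C to rt
Reagents that add atoms: none
Why: Phenoxide C-alkylation with an allylic bromide; in water the polyphenoxide of 1 reacts at its two equivalent free ring carbons (C3, C5), and the formyl group damps the ring enough to limit geminal dialkylation.

Step 2
Reactants: 3 2,4,6-trihydroxy-3,5-diprenylbenzaldehyde
Product: 4 2-hydroxy-4,6-bis(tert-butyldimethylsilyloxy)-3,5-diprenylbenzaldehyde
Conditions: TBSCl (2.2 equiv), imidazole, DMF, 0 °C to rt
Reagents that add atoms: tert-butyldimethylsilyl chloride, CC(C)(C)[Si](C)(C)Cl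
Why: Phenol silylation; the acidic, non-chelated 4-hydroxyl reacts first, then the ortho hydroxyl that is not hydrogen-bonded to the aldehyde, and the remaining chelated, flanked hydroxyl stays free for methide formation (the two ortho hydroxyls are equivalent, so one bis-ether results).

Step 3
Reactants: 5 2,4-dihydroxybenzaldehyde; 6 3-chloro-3-methylbut-1-yne
Product: 7 2-hydroxy-4-[(2-methylbut-3-yn-2-yl)oxy]benzaldehyde
Conditions: 6 (1.5 equiv), K2CO3, KI (cat.), CuI (cat.), acetone, 55 °C
Reagents that add atoms: none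
Why: Copper-assisted O-alkylation of a phenol with a tertiary propargylic chloride; only the 4-hydroxyl reacts because it is the more acidic and is not tied to the aldehyde by a hydrogen bond.

Step 4
Reactants: 7 2-hydroxy-4-[(2-methylbut-3-yn-2-yl)oxy]benzaldehyde
Product: 9 2,4-dihydroxy-3-prenylbenzaldehyde, via dimethylallyl aryl ether 8 (not isolated)
Conditions: H2 (1 atm), Pd/CaCO3 poisoned with Pb(OAc)2 (Lindlar catalyst), quinoline, toluene, rt; filter through Celite; filtrate at 110 °C
Reagents that add atoms: none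
Why: Lindlar semi-hydrogenation stops at the terminal alkene, and the aromatic Claisen rearrangement ([3,3]) then moves the dimethylallyl group from O4 to C3 with allylic transposition to the linear prenyl group; C3 is preferred over C5 because the chelated ring has more double-bond character at C3–C4.

Step 5
Reactants: 9 2,4-dihydroxy-3-prenylbenzaldehyde
Product: 10 2-hydroxy-3-prenyl-4-(triisopropylsilyloxy)benzaldehyde
Conditions: TIPSCl (1.1 equiv), imidazole, DMF, 0 °C to rt
Reagents that add atoms: triisopropylsilyl chloride, CC(C)[Si](Cl)(C(C)C)C(C)C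
Why: Selective phenol silylation; the 2-hydroxyl is chelated to the aldehyde and does not compete with the 4-hydroxyl for the bulky chloride.

Step 6
Reactants: 10 2-hydroxy-3-prenyl-4-(triisopropylsilyloxy)benzaldehyde
Product: 11 2-hydroxy-3-prenyl-4-(triisopropylsilyloxy)styrene
Conditions: Ph3PCH3Br (2.5 equiv), NaN(SiMe3)2 (2.4 equiv), THF, 0 °C to rt; product kept cold and used promptly
Reagents that add atoms: methyltriphenylphosphonium bromide, C[P+](c1ccccc1)(c1ccccc1)c1ccccc1.[Br-]
Why: Wittig methylenation; one equivalent of ylide is spent on the phenol and the excess converts the aldehyde, the usual entry to 2-vinylphenols, and the hindered TIPS ether tolerates the alkoxide-free ylide.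

Step 7
Reactants: 4 2-hydroxy-4,6-bis(tert-butyldimethylsilyloxy)-3,5-diprenylbenzaldehyde; 12 triethyl orthoformate; 11 2-hydroxy-3-prenyl-4-(triisopropylsilyloxy)styrene
Product: 15 (2S)-4-ethoxy-5,7-bis(tert-butyldimethylsilyloxy)-2-[2-hydroxy-3-prenyl-4-(triisopropylsilyloxy)phenyl]-6,8-diprenylchroman (both C4 epimers), via diethyl acetal 13 (not isolated), via ethoxy ortho-quinone methide 14 (not isolated)
Conditions: (R)-TRIP (10 mol%), 12 (2 equiv), 5 Å MS, toluene, rt; then 11 (1.3 equiv, slow addition), −20 °C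
Reagents that add atoms: none
Why: Proposed new method: acid catalysis converts 4 and the orthoformate into acetal 13, which loses ethanol to the ethoxy ortho-quinone methide 14 held as a hydrogen-bonded pair with the chiral phosphate; the terminal CH2 of 11 attacks the methide carbon (C3–C4) and the ring-A oxygen then collapses onto the benzylic cation stabilised by the 2-hydroxy-4-silyloxyaryl group (O1–C2), an asynchronous inverse-demand oxa-[4+2]. The closest known reactions are the achiral acid-catalysed three-component synthesis of 4-alkoxyflavans from salicylaldehydes, orthoformates and styrenes and the chiral phosphoric acid-catalysed [4+2] of aryl-substituted ortho-quinone methides with 2-hydroxystyrenes; their combination on an alkoxy methide is the untested part. Ring C closes as a six-membered pyran by hetero-Diels–Alder cycloaddition across the C4a–C8a edge of ring A. C2 is set by the catalyst, whose phosphoryl oxygen holds the free 2-hydroxyl of 11 while its acidic OH holds the methide carbonyl, so that one face of the styrene is presented (planned: the face leading to 2S); C4 is left uncontrolled because it becomes the carbonyl carbon. Regiochemistry follows from polarity (nucleophilic CH2 onto the electrophilic methide carbon), a single chroman can form because only one ortho hydroxyl of 4 is free, and the silyl ethers on O5 and O7 stop the adduct from forming a second methide or ionising readily at C4.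

Step 8
Reactants: 15 (2S)-4-ethoxyflavan with free 2'-hydroxyl
Product: 16 (2S)-4-ethoxy-5,7-bis(tert-butyldimethylsilyloxy)-2-[2-(tert-butyldimethylsilyloxy)-3-prenyl-4-(triisopropylsilyloxy)phenyl]-6,8-diprenylchroman (both C4 epimers)
Conditions: TBSCl (1.5 equiv), imidazole, DMAP (cat.), DMF, rt
Reagents that add atoms: tert-butyldimethylsilyl chloride, CC(C)(C)[Si](C)(C)Cl
Why: Phenol silylation under basic, non-ionising conditions; it caps the only free hydroxyl so that it cannot add to C4 when that carbon is ionised in step 9.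

Step 9
Reactants: 16 fully silylated (2S)-4-ethoxyflavan
Product: 17 (2S)-5,7-bis(tert-butyldimethylsilyloxy)-2-[2-(tert-butyldimethylsilyloxy)-3-prenyl-4-(triisopropylsilyloxy)phenyl]-6,8-diprenylchroman-4-ol (both C4 epimers)
Conditions: TsOH·H2O (10 mol%), THF/H2O 4:1, rt
Reagents that add atoms: water, O
Why: SN1 solvolysis of a benzylic ether whose cation is stabilised by O1, O5 and O7 (ortho, ortho and para to C4a); water in large excess captures it, both C4 epimers converge on the alcohol, and C2 is not involved.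

Step 10
Reactants: 17 (2S)-flavan-4-ol
Product: 18 (2S)-5,7-bis(tert-butyldimethylsilyloxy)-2-[2-(tert-butyldimethylsilyloxy)-3-prenyl-4-(triisopropylsilyloxy)phenyl]-6,8-diprenylchroman-4-one
Conditions: Dess–Martin periodinane (1.5 equiv), pyridine, CH2Cl2, 0 °C to rt
Reagents that add atoms: none
Why: Dess–Martin oxidation of a secondary benzylic alcohol to the aryl ketone; the C4 stereocentre disappears, and the pyridine buffer avoids both acid ionisation at C4 and base-induced ring opening, so C2 stays S.

Step 11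
Reactants: 18 (2S)-tetrasilyl flavanone
Product: 19 (2S)-5,7-dihydroxy-2-(2,4-dihydroxy-3-prenylphenyl)-6,8-diprenylchroman-4-one (target)
Conditions: HF·pyridine (excess), pyridine, THF, 0 °C to rt
Reagents that add atoms: none
Why: Fluoride cleavage of the four aryl silyl ethers, driven by Si–F bond formation; the buffered, weakly acidic medium avoids the phenoxide-triggered retro-oxa-Michael opening to the chalcone, so C2 keeps its S configuration, and the prenyl groups are not touched.

**Compound list**

1 | 2,4,6-trihydroxybenzaldehyde | O=Cc1c(O)cc(O)cc1O | starting material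
2 | prenyl bromide (1-bromo-3-methylbut-2-ene) | CC(C)=CCBr | starting material
3 | 2,4,6-trihydroxy-3,5-diprenylbenzaldehyde | CC(C)=CCc1c(O)c(C=O)c(O)c(CC=C(C)C)c1O | intermediate
4 | 2-hydroxy-4,6-bis(tert-butyldimethylsilyloxy)-3,5-diprenylbenzaldehyde | CC(C)=CCc1c(O)c(C=O)c(O[Si](C)(C)C(C)(C)C)c(CC=C(C)C)c1O[Si](C)(C)C(C)(C)C | intermediate
5 | 2,4-dihydroxybenzaldehyde | O=Cc1ccc(O)cc1O | starting material
6 | 3-chloro-3-methylbut-1-yne | C#CC(C)(C)Cl | starting material
7 | 2-hydroxy-4-[(2-methylbut-3-yn-2-yl)oxy]benzaldehyde | C#CC(C)(C)Oc1ccc(C=O)c(O)c1 | intermediate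
8 | 2-hydroxy-4-[(2-methylbut-3-en-2-yl)oxy]benzaldehyde (not isolated) | C=CC(C)(C)Oc1ccc(C=O)c(O)c1 | intermediate
9 | 2,4-dihydroxy-3-prenylbenzaldehyde | CC(C)=CCc1c(O)ccc(C=O)c1O | intermediate
10 | 2-hydroxy-3-prenyl-4-(triisopropylsilyloxy)benzaldehyde | CC(C)=CCc1c(O[Si](C(C)C)(C(C)C)C(C)C)ccc(C=O)c1O | intermediate
11 | 2-hydroxy-3-prenyl-4-(triisopropylsilyloxy)styrene | C=Cc1ccc(O[Si](C(C)C)(C(C)C)C(C)C)c(CC=C(C)C)c1O | intermediate
12 | triethyl orthoformate | CCOC(OCC)OCC | starting material
13 | diethyl acetal of 4 (not isolated) | CCOC(OCC)c1c(O)c(CC=C(C)C)c(O[Si](C)(C)C(C)(C)C)c(CC=C(C)C)c1O[Si](C)(C)C(C)(C)C | intermediate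
14 | 6-(ethoxymethylidene)-3,5-bis(tert-butyldimethylsilyloxy)-2,4-diprenylcyclohexa-2,4-dien-1-one, the ethoxy ortho-quinone methide (not isolated) | CCOC=C1C(=O)C(CC=C(C)C)=C(O[Si](C)(C)C(C)(C)C)C(CC=C(C)C)=C1O[Si](C)(C)C(C)(C)C | intermediate
15 | (2S)-4-ethoxy-5,7-bis(tert-butyldimethylsilyloxy)-2-[2-hydroxy-3-prenyl-4-(triisopropylsilyloxy)phenyl]-6,8-diprenylchroman, C4 epimers | CC(C)=CCc1c(O[Si](C(C)C)(C(C)C)C(C)C)ccc([C@@H]2CC(OCC)c3c(O[Si](C)(C)C(C)(C)C)c(CC=C(C)C)c(O[Si](C)(C)C(C)(C)C)c(CC=C(C)C)c3O2)c1O | intermediate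
16 | (2S)-4-ethoxy-5,7-bis(tert-butyldimethylsilyloxy)-2-[2-(tert-butyldimethylsilyloxy)-3-prenyl-4-(triisopropylsilyloxy)phenyl]-6,8-diprenylchroman, C4 epimers | CC(C)=CCc1c(O[Si](C(C)C)(C(C)C)C(C)C)ccc([C@@H]2CC(OCC)c3c(O[Si](C)(C)C(C)(C)C)c(CC=C(C)C)c(O[Si](C)(C)C(C)(C)C)c(CC=C(C)C)c3O2)c1O[Si](C)(C)C(C)(C)C | intermediate
17 | (2S)-5,7-bis(tert-butyldimethylsilyloxy)-2-[2-(tert-butyldimethylsilyloxy)-3-prenyl-4-(triisopropylsilyloxy)phenyl]-6,8-diprenylchroman-4-ol, C4 epimers | CC(C)=CCc1c(O[Si](C(C)C)(C(C)C)C(C)C)ccc([C@@H]2CC(O)c3c(O[Si](C)(C)C(C)(C)C)c(CC=C(C)C)c(O[Si](C)(C)C(C)(C)C)c(CC=C(C)C)c3O2)c1O[Si](C)(C)C(C)(C)C | intermediate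
18 | (2S)-5,7-bis(tert-butyldimethylsilyloxy)-2-[2-(tert-butyldimethylsilyloxy)-3-prenyl-4-(triisopropylsilyloxy)phenyl]-6,8-diprenylchroman-4-one | CC(C)=CCc1c(O[Si](C(C)C)(C(C)C)C(C)C)ccc([C@@H]2CC(=O)c3c(O[Si](C)(C)C(C)(C)C)c(CC=C(C)C)c(O[Si](C)(C)C(C)(C)C)c(CC=C(C)C)c3O2)c1O[Si](C)(C)C(C)(C)C | intermediate
19 | (2S)-5,7-dihydroxy-2-(2,4-dihydroxy-3-prenylphenyl)-6,8-diprenylchroman-4-one | CC(C)=CCc1c(O)ccc([C@@H]2CC(=O)c3c(O)c(CC=C(C)C)c(O)c(CC=C(C)C)c3O2)c1O | target

**Totals**

Total step count: 11. Longest linear sequence: 9 steps (steps 3–11, from 2,4-dihydroxybenzaldehyde).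

**Steps most likely to fail**

Step 7 (the step that bears the label "Proposed new method:"). The likely failure is poor facial selectivity in the styrene addition, or loss of enantiopurity through slow catalysis that lets the acid-sensitive styrene self-condense or lets the adduct re-ionise. The fallback gives up catalyst control and separates the enantiomers later, using known reactions only. It sets out from 4, 11 and 12, which are combined under an achiral Brønsted acid (pyridinium p-toluenesulfonate, toluene, rt) in the established three-component manner to give racemic 4-ethoxy-5,7-bis(tert-butyldimethylsilyloxy)-2-[2-hydroxy-3-prenyl-4-(triisopropylsilyloxy)phenyl]-6,8-diprenylchroman F1. Silylation as in step 8 gives the racemic tetrasilyl 4-ethoxyflavan F2, hydrolysis as in step 9 gives the racemic flavan-4-ol F3, and oxidation as in step 10 gives the racemic tetrasilyl flavanone F4. F4 is then subjected to kinetic resolution by asymmetric transfer hydrogenation (RuCl(p-cymene)(TsDPEN) in the antipode that reduces the 2R ketone, HCO2H/Et3N). This converts the unwanted enantiomer into the (2R,4R)-cis-flavan-4-ol F5 and leaves the 2S ketone, which is separated by chromatography. The fallback returns to the route at 18.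

Step 9. The likely failure is E1 loss of ethanol to the flav-3-ene in competition with water capture, together with acid-induced C2–O1 heterolysis (erosion at C2) or partial desilylation. The fallback replaces solvolysis by oxidation and sets out from 16. DDQ in CH2Cl2/pH 7 buffer at 0 °C abstracts hydride from the electron-rich C4–H of the benzylic ethyl ether, water adds to the oxocarbenium ion, and the hemiketal collapses to the ketone. The silylated phenols block the chromene-forming pathway that DDQ opens for free ortho-prenylphenols. It returns to the route at 18, bypasses step 10 and makes no new isolated compound (F0).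

Step 1. The likely failure is poor chemoselectivity: O-alkylation, stopping at the mono-prenyl stage, or geminal dialkylation with dearomatisation. The fallback installs each prenyl group by O-alkylation and Claisen rearrangement, as in steps 3 and 4, and sets out from 1. Selective 4-O-alkylation with 6 (K2CO3, KI, CuI, acetone) gives 2,6-dihydroxy-4-[(2-methylbut-3-yn-2-yl)oxy]benzaldehyde F6. Lindlar semi-hydrogenation gives 2,6-dihydroxy-4-[(2-methylbut-3-en-2-yl)oxy]benzaldehyde F7, which rearranges on heating to 2,4,6-trihydroxy-3-prenylbenzaldehyde F8. A second 4-O-alkylation with 6 gives 2,6-dihydroxy-3-prenyl-4-[(2-methylbut-3-yn-2-yl)oxy]benzaldehyde F9, and semi-hydrogenation gives 2,6-dihydroxy-3-prenyl-4-[(2-methylbut-3-en-2-yl)oxy]benzaldehyde F10. Claisen rearrangement of F10 can only end at the one free ortho carbon, C5, and the fallback returns to the route at 3.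

**Further compounds**

F1 | step 7 | racemic 4-ethoxy-5,7-bis(tert-butyldimethylsilyloxy)-2-[2-hydroxy-3-prenyl-4-(triisopropylsilyloxy)phenyl]-6,8-diprenylchroman | CC(C)=CCc1c(O[Si](C(C)C)(C(C)C)C(C)C)ccc(C2CC(OCC)c3c(O[Si](C)(C)C(C)(C)C)c(CC=C(C)C)c(O[Si](C)(C)C(C)(C)C)c(CC=C(C)C)c3O2)c1O
F2 | step 7 | racemic 4-ethoxy-5,7-bis(tert-butyldimethylsilyloxy)-2-[2-(tert-butyldimethylsilyloxy)-3-prenyl-4-(triisopropylsilyloxy)phenyl]-6,8-diprenylchroman | CC(C)=CCc1c(O[Si](C(C)C)(C(C)C)C(C)C)ccc(C2CC(OCC)c3c(O[Si](C)(C)C(C)(C)C)c(CC=C(C)C)c(O[Si](C)(C)C(C)(C)C)c(CC=C(C)C)c3O2)c1O[Si](C)(C)C(C)(C)C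
F3 | step 7 | racemic 5,7-bis(tert-butyldimethylsilyloxy)-2-[2-(tert-butyldimethylsilyloxy)-3-prenyl-4-(triisopropylsilyloxy)phenyl]-6,8-diprenylchroman-4-ol | CC(C)=CCc1c(O[Si](C(C)C)(C(C)C)C(C)C)ccc(C2CC(O)c3c(O[Si](C)(C)C(C)(C)C)c(CC=C(C)C)c(O[Si](C)(C)C(C)(C)C)c(CC=C(C)C)c3O2)c1O[Si](C)(C)C(C)(C)C
F4 | step 7 | racemic 5,7-bis(tert-butyldimethylsilyloxy)-2-[2-(tert-butyldimethylsilyloxy)-3-prenyl-4-(triisopropylsilyloxy)phenyl]-6,8-diprenylchroman-4-one | CC(C)=CCc1c(O[Si](C(C)C)(C(C)C)C(C)C)ccc(C2CC(=O)c3c(O[Si](C)(C)C(C)(C)C)c(CC=C(C)C)c(O[Si](C)(C)C(C)(C)C)c(CC=C(C)C)c3O2)c1O[Si](C)(C)C(C)(C)C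
F5 | step 7 | (2R,4R)-cis-5,7-bis(tert-butyldimethylsilyloxy)-2-[2-(tert-butyldimethylsilyloxy)-3-prenyl-4-(triisopropylsilyloxy)phenyl]-6,8-diprenylchroman-4-ol | CC(C)=CCc1c(O[Si](C(C)C)(C(C)C)C(C)C)ccc([C@H]2C[C@@H](O)c3c(O[Si](C)(C)C(C)(C)C)c(CC=C(C)C)c(O[Si](C)(C)C(C)(C)C)c(CC=C(C)C)c3O2)c1O[Si](C)(C)C(C)(C)C
F0 | step 9 | none | none
F6 | step 1 | 2,6-dihydroxy-4-[(2-methylbut-3-yn-2-yl)oxy]benzaldehyde | C#CC(C)(C)Oc1cc(O)c(C=O)c(O)c1
F7 | step 1 | 2,6-dihydroxy-4-[(2-methylbut-3-en-2-yl)oxy]benzaldehyde | C=CC(C)(C)Oc1cc(O)c(C=O)c(O)c1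
F8 | step 1 | 2,4,6-trihydroxy-3-prenylbenzaldehyde | CC(C)=CCc1c(O)cc(O)c(C=O)c1O
F9 | step 1 | 2,6-dihydroxy-3-prenyl-4-[(2-methylbut-3-yn-2-yl)oxy]benzaldehyde | C#CC(C)(C)Oc1cc(O)c(C=O)c(O)c1CC=C(C)C
F10 | step 1 | 2,6-dihydroxy-3-prenyl-4-[(2-methylbut-3-en-2-yl)oxy]benzaldehyde | C=CC(C)(C)Oc1cc(O)c(C=O)c(O)c1CC=C(C)C
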